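**Retrosynthetic overview**
- Feature: ring A is a fully substituted benzene in which the free C5–OH stands para to the C8–OMe, and it is fused to pyranone ring C along C4a–C8a. This hydroquinone-monoether pattern maps onto a chromium carbene + alkyne + CO benzannulation (C8 = carbene carbon, C7/C6 = alkyne carbons, C5 = a carbonyl ligand, C8a/C4a = C2/C3 of a 4-pyranone).
- End game: O-benzyl removal ⇐ 6,7-di-O-methylation ⇐ oxidation of two C–B bonds, so a symmetrical diborylethyne carries the latent C6 and C7 oxygens.
- The carbene complex ⇐ 6-aryl-4-oxopyran-2-carbonyl chloride + Na2Cr(CO)5. The pyranone ester ⇐ cyclodehydration of a triketo ester made by two Claisen condensations (ethyl acetate, diethyl oxalate) on di-O-benzylated 2,4-dihydroxyacetophenone.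
- Ring order: ring B is bought, ring C is closed second, ring A is closed last.

Key step: step 9

Remark: 1,3-dicarbonyl compounds are drawn as keto tautomers although they are largely enolized. In the SMILES strings carbonyl ligands are written Cr=C=O and the η6 complex 19 is written as two fragments.

Step 1
Reactants: 1 2,4-dihydroxyacetophenone
Product: 2 2,4-dibenzyloxyacetophenone
Conditions: BnBr (2.5 equiv), K2CO3 (3 equiv), DMF, 80 °C
Reagents that add atoms: benzyl bromide, BrCc1ccccc1
Why: Williamson ether synthesis, in which excess halide and heat in a dipolar solvent also alkylate the hydrogen-bonded 2-OH, and benzyl is chosen because it survives base, mild acid, low-valent chromium and peroxide yet leaves by hydrogenolysis at the end.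

Step 2
Reactants: 2 2,4-dibenzyloxyacetophenone; 3 ethyl acetate
Product: 4 1-(2,4-dibenzyloxyphenyl)butane-1,3-dione
Conditions: NaH (2.5 equiv), 3 (5 equiv), THF, reflux; then 1 M HCl
Reagents that add atoms: none
Why: Crossed Claisen condensation of the methyl ketone enolate with ethyl acetate, driven forward by irreversible deprotonation of the 1,3-diketone as it forms.

Step 3
Reactants: 4 1-(2,4-dibenzyloxyphenyl)butane-1,3-dione; 5 diethyl oxalate
Product: 6 ethyl 6-(2,4-dibenzyloxyphenyl)-2,4,6-trioxohexanoate
Conditions: LiN(iPr)2 (2.3 equiv), THF, −78 to 0 °C; 5 (1.5 equiv), −78 to 0 °C; then 1 M HCl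
Reagents that add atoms: none
Why: Claisen acylation of a 1,3-diketone dianion, in which the second deprotonation creates the more reactive terminal carbanion, so the non-enolizable oxalate is attacked by C4 (the former methyl group) and not by the central carbon.

Step 4
Reactants: 6 ethyl 6-(2,4-dibenzyloxyphenyl)-2,4,6-trioxohexanoate
Product: 7 ethyl 6-(2,4-dibenzyloxyphenyl)-4-oxo-4H-pyran-2-carboxylate
Conditions: HCl (1.25 M in EtOH), 60 °C
Reagents that add atoms: none
Why: Acid-catalysed cyclodehydration of a 1,3,5-tricarbonyl chain (6-exo-trig attack of an enol oxygen on the carbonyl five atoms away, then loss of water) is the standard entry to 4-pyranones, both directions of closure give the same ring C, and ethanol keeps the ethyl ester intact.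

Step 5
Reactants: 7 ethyl 6-(2,4-dibenzyloxyphenyl)-4-oxo-4H-pyran-2-carboxylate
Product: 8 6-(2,4-dibenzyloxyphenyl)-4-oxo-4H-pyran-2-carboxylic acid
Conditions: LiOH (1.1 equiv), THF/H2O, 0 °C; then 1 M HCl to pH 2
Reagents that add atoms: lithium hydroxide, [Li+].[OH-]
Why: Saponification of an ester activated by the electron-poor ring should be fast at 0 °C with about one equivalent of hydroxide, and any pyranone opened by conjugate attack recloses to the same acid on acidification.

Step 6
Reactants: 8 6-(2,4-dibenzyloxyphenyl)-4-oxo-4H-pyran-2-carboxylic acid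
Product: 9 6-(2,4-dibenzyloxyphenyl)-4-oxo-4H-pyran-2-carbonyl chloride
Conditions: (COCl)2 (1.3 equiv), DMF (cat.), CH2Cl2, 0 °C to rt; evaporate, use at once
Reagents that add atoms: oxalyl chloride, O=C(Cl)C(=O)Cl
Why: Vilsmeier-type conversion of a carboxylic acid into its chloride, as practised on chromone-2- and 4-pyranone-2-carboxylic acids, leaves the benzyl ethers and the ring carbonyl untouched.

Step 7
Reactants: 9 6-(2,4-dibenzyloxyphenyl)-4-oxo-4H-pyran-2-carbonyl chloride; 10 chromium hexacarbonyl Cr(CO)6
Product: 13 pentacarbonyl{[6-(2,4-dibenzyloxyphenyl)-4-oxo-4H-pyran-2-yl](methoxy)methylidene}chromium, via disodium pentacarbonylchromate 11 (not isolated), via sodium acylpentacarbonylchromate 12 (not isolated)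
Conditions: 10 (1.1 equiv), NaC10H8 (2.0 equiv, stock solution), THF, −78 °C; 9, −78 to 0 °C; evaporate; Me3OBF4 (1.0 equiv), CH2Cl2, −20 to 0 °C
Reagents that add atoms: trimethyloxonium tetrafluoroborate, C[O+](C)C.F[B-](F)(F)F
Why: Semmelhack–Hegedus route to Fischer carbene complexes, in which two-electron reduction of 10 gives the strongly nucleophilic dianion 11, the acid chloride acylates it at chromium faster than it can touch the vinylogous-ester carbonyl, and the anionic acylate oxygen of 12 takes the single equivalent of Meerwein salt ahead of the neutral pyranone oxygen.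

Step 8
Reactants: 14 trichloroethylene; 15 2-isopropoxy-4,4,5,5-tetramethyl-1,3,2-dioxaborolane
Product: 18 1,2-bis(4,4,5,5-tetramethyl-1,3,2-dioxaborolan-2-yl)ethyne, via dilithioacetylene 16 (not isolated), via dilithium ethynediylbis(borate) 17 (not isolated)
Conditions: n-BuLi (3.0 equiv), Et2O/THF, −78 °C to rt; 15 (2.0 equiv), −78 °C; HCl (2.0 equiv, 2 M in Et2O), −78 °C to rt; filter, recrystallize
Reagents that add atoms: none
Why: Elimination and chlorine–lithium exchange turn trichloroethylene into dilithioacetylene, which adds to the boron of two molecules of 15, and anhydrous HCl strips isopropoxide from the bis(borate), which is the standard borate route to alkynylboronic esters.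

Step 9
Reactants: 13 pentacarbonyl{[6-(2,4-dibenzyloxyphenyl)-4-oxo-4H-pyran-2-yl](methoxy)methylidene}chromium; 18 1,2-bis(4,4,5,5-tetramethyl-1,3,2-dioxaborolan-2-yl)ethyne
Product: 20 2-(2,4-dibenzyloxyphenyl)-5-hydroxy-8-methoxy-6,7-bis(pinacolboryl)chromen-4-one, via tricarbonylchromium arene complex 19 (not isolated)
Conditions: 18 (2.5 equiv), THF (0.2 M), 55 °C, Ar; then air, Et2O/CH2Cl2, daylight, rt; short silica column
Reagents that add atoms: none
Why: Heating expels a cis CO ligand from 13, the alkyne 18 binds and inserts into the Cr=C bond (C8–C7), and a CO ligand migrates to the new carbene carbon (C6–C5) to give a chromium-bound dienylketene. Ring A then closes by a six-electron electrocyclization between the ketene carbon and pyranone C3 (C5–C4a), a polarity-matched union because C3 is the nucleophilic enol-ether β-carbon of the O1–C2=C3 unit, and the cyclohexadienone formed enolizes at once since its C4a–H lies between two carbonyl groups. The step is a Dötz benzannulation whose closest relatives are the annulations of cyclic α-alkoxyalkenyl and 2-furyl methoxycarbene complexes of chromium and those that use alkynyl pinacolboronates, although this pairing of an acceptor-bearing pyranonyl carbene and a doubly borylated alkyne has not been tried. No stereocenter arises, and the symmetrical alkyne makes both insertion orientations identical, so the carbene OMe must end at C8 and the inserted CO as the C5–OH. What the step needs is chemoselectivity for CO insertion and closure at carbon over cyclopentannulation, furan formation or arrest at the ketene, and this is favoured by the alkoxy (not amino) donor on chromium, by an alkenyl rather than benzenoid terminus, by an ether solvent free of nitrile or amide donors and by a high alkyne concentration. Air rather than a cerium or iron oxidant frees the arene from Cr(CO)3, so that the hydroquinone monoether is not carried on to the quinone.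

Step 10
Reactants: 20 2-(2,4-dibenzyloxyphenyl)-5-hydroxy-8-methoxy-6,7-bis(pinacolboryl)chromen-4-one
Product: 21 2-(2,4-dibenzyloxyphenyl)-5,6,7-trihydroxy-8-methoxychromen-4-one
Conditions: 30% aq H2O2 (5 equiv), pH 7 buffer (NaH2PO4/Na2HPO4), THF, 0 °C to rt, Ar; Na2S2O3 quench; use without delay
Reagents that add atoms: hydrogen peroxide, OO
Why: Peroxide oxidation of arylboronic esters (hydroperoxide adds to boron, the aryl group migrates from B to O at the same ring position, the borate ester hydrolyses) is general, and neutral buffer, low temperature and exclusion of air and chromium residues protect the electron-rich triol and the C2–C3 double bond.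

Step 11
Reactants: 21 2-(2,4-dibenzyloxyphenyl)-5,6,7-trihydroxy-8-methoxychromen-4-one
Product: 22 2-(2,4-dibenzyloxyphenyl)-5-hydroxy-6,7,8-trimethoxychromen-4-one
Conditions: MeI (2.2 equiv), K2CO3 (2.2 equiv), degassed acetone, rt to 40 °C, Ar
Reagents that add atoms: iodomethane, CI
Why: Williamson methylation under weak base discriminates by acidity and hydrogen bonding, so the 7-OH and 6-OH are ionized and alkylated while the 5-OH stays locked in its six-membered hydrogen bond to the C4 carbonyl, a selectivity long used on 5,6,7-trihydroxyflavones.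

Step 12
Reactants: 22 2-(2,4-dibenzyloxyphenyl)-5-hydroxy-6,7,8-trimethoxychromen-4-one
Product: 23 Tamadone, 2-(2,4-dihydroxyphenyl)-5-hydroxy-6,7,8-trimethoxychromen-4-one
Conditions: H2 (1 atm), 10% Pd/C, EtOAc/MeOH, rt
Reagents that add atoms: none
Why: Catalytic hydrogenolysis cleaves both benzylic C–O bonds under neutral conditions at 1 atm, where aryl methyl ethers and the conjugated C2–C3 bond of a flavone are not reduced.

**Compound list**
1 | 2,4-dihydroxyacetophenone | CC(=O)c1ccc(O)cc1O | starting material
2 | 2,4-dibenzyloxyacetophenone | CC(=O)c1ccc(OCc2ccccc2)cc1OCc1ccccc1 | intermediate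
3 | ethyl acetate | CCOC(C)=O | starting material
4 | 1-(2,4-dibenzyloxyphenyl)butane-1,3-dione | CC(=O)CC(=O)c1ccc(OCc2ccccc2)cc1OCc1ccccc1 | intermediate
5 | diethyl oxalate | CCOC(=O)C(=O)OCC | starting material
6 | ethyl 6-(2,4-dibenzyloxyphenyl)-2,4,6-trioxohexanoate | CCOC(=O)C(=O)CC(=O)CC(=O)c1ccc(OCc2ccccc2)cc1OCc1ccccc1 | intermediate
7 | ethyl 6-(2,4-dibenzyloxyphenyl)-4-oxo-4H-pyran-2-carboxylate | CCOC(=O)c1cc(=O)cc(-c2ccc(OCc3ccccc3)cc2OCc2ccccc2)o1 | intermediate
8 | 6-(2,4-dibenzyloxyphenyl)-4-oxo-4H-pyran-2-carboxylic acid | O=C(O)c1cc(=O)cc(-c2ccc(OCc3ccccc3)cc2OCc2ccccc2)o1 | intermediate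
9 | 6-(2,4-dibenzyloxyphenyl)-4-oxo-4H-pyran-2-carbonyl chloride | O=C(Cl)c1cc(=O)cc(-c2ccc(OCc3ccccc3)cc2OCc2ccccc2)o1 | intermediate
10 | chromium hexacarbonyl Cr(CO)6 | O=C=[Cr](=C=O)(=C=O)(=C=O)(=C=O)=C=O | starting material
11 | disodium pentacarbonylchromate Na2Cr(CO)5 (not isolated) | [Na+].[Na+].O=C=[Cr-2](=C=O)(=C=O)(=C=O)=C=O | intermediate
12 | sodium pentacarbonyl[6-(2,4-dibenzyloxyphenyl)-4-oxo-4H-pyran-2-carbonyl]chromate (not isolated) | [Na+].[O-]C(c1cc(=O)cc(-c2ccc(OCc3ccccc3)cc2OCc2ccccc2)o1)=[Cr](=C=O)(=C=O)(=C=O)(=C=O)=C=O | intermediate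
13 | pentacarbonyl{[6-(2,4-dibenzyloxyphenyl)-4-oxo-4H-pyran-2-yl](methoxy)methylidene}chromium | COC(c1cc(=O)cc(-c2ccc(OCc3ccccc3)cc2OCc2ccccc2)o1)=[Cr](=C=O)(=C=O)(=C=O)(=C=O)=C=O | intermediate
14 | trichloroethylene | ClC=C(Cl)Cl | starting material
15 | 2-isopropoxy-4,4,5,5-tetramethyl-1,3,2-dioxaborolane | CC(C)OB1OC(C)(C)C(C)(C)O1 | starting material
16 | dilithioacetylene (not isolated) | [Li]C#C[Li] | intermediate
17 | dilithium ethyne-1,2-diylbis[isopropoxy(pinacolato)borate] (not isolated) | [Li+].[Li+].CC(C)O[B-]1(C#C[B-]2(OC(C)C)OC(C)(C)C(C)(C)O2)OC(C)(C)C(C)(C)O1 | intermediate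
18 | 1,2-bis(4,4,5,5-tetramethyl-1,3,2-dioxaborolan-2-yl)ethyne | CC1(C)OB(C#CB2OC(C)(C)C(C)(C)O2)OC1(C)C | intermediate
19 | tricarbonylchromium complex of 20, η6-bound through ring A (not isolated) | COc1c(B2OC(C)(C)C(C)(C)O2)c(B2OC(C)(C)C(C)(C)O2)c(O)c2c(=O)cc(-c3ccc(OCc4ccccc4)cc3OCc3ccccc3)oc12.O=C=[Cr](=C=O)=C=O | intermediate
20 | 2-(2,4-dibenzyloxyphenyl)-5-hydroxy-8-methoxy-6,7-bis(pinacolboryl)chromen-4-one | COc1c(B2OC(C)(C)C(C)(C)O2)c(B2OC(C)(C)C(C)(C)O2)c(O)c2c(=O)cc(-c3ccc(OCc4ccccc4)cc3OCc3ccccc3)oc12 | intermediate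
21 | 2-(2,4-dibenzyloxyphenyl)-5,6,7-trihydroxy-8-methoxychromen-4-one | COc1c(O)c(O)c(O)c2c(=O)cc(-c3ccc(OCc4ccccc4)cc3OCc3ccccc3)oc12 | intermediate
22 | 2-(2,4-dibenzyloxyphenyl)-5-hydroxy-6,7,8-trimethoxychromen-4-one | COc1c(OC)c(O)c2c(=O)cc(-c3ccc(OCc4ccccc4)cc3OCc3ccccc3)oc2c1OC | intermediate
23 | Tamadone, 2-(2,4-dihydroxyphenyl)-5-hydroxy-6,7,8-trimethoxychromen-4-one | COc1c(OC)c(O)c2c(=O)cc(-c3ccc(O)cc3O)oc2c1OC | target

**Totals**
Total step count: 12.
Longest linear sequence: 11 (steps 1–7 and 9–12). Step 8 is a one-step side branch.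

**Three steps most likely to fail**

1. Step 9.
- Risk: the two bulky pinacolboryl groups may slow alkyne uptake so far that the acceptor-substituted carbene complex decays first.
- Risk: after insertion the sequence may stall before ring closure, as doubly silylated alkynes are known to do, or it may skip CO insertion.
- Risk: the crowded C–B bond next to the new phenol may be lost by protodeboronation during demetallation and chromatography.
- Fallback, from 2 back to 22: ring A is bought rather than built. Ortoleva–King reaction of 2 (I2, pyridine, 100 °C) should give 1-[2-(2,4-dibenzyloxyphenyl)-2-oxoethyl]pyridinium iodide F1. Cleavage of F1 with aqueous NaOH gives 2,4-dibenzyloxybenzoic acid F2, and (COCl)2 with catalytic DMF converts this into 2,4-dibenzyloxybenzoyl chloride F3. The lithium dianion of purchased 2'-hydroxy-3',4',5',6'-tetramethoxyacetophenone F4 (LiN(SiMe3)2, THF, −78 °C) is C-acylated by F3 to 1-(2,4-dibenzyloxyphenyl)-3-(2-hydroxy-3,4,5,6-tetramethoxyphenyl)propane-1,3-dione F5, the one-flask form of the Baker–Venkataraman sequence. Catalytic H2SO4 in AcOH closes ring C to 2-(2,4-dibenzyloxyphenyl)-5,6,7,8-tetramethoxychromen-4-one F6. BCl3 (1.1 equiv, CH2Cl2, −78 to −20 °C), held by the C4 carbonyl, removes only the peri 5-O-methyl group and gives 22.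

2. Step 7.
- Risk: the acylate carries an acceptor ring and is a weak oxygen nucleophile, so methyl transfer may be slow and drift to the pyranone carbonyl oxygen (pyrylium formation). The salt may also decay during the solvent switch.
- Risk: electron transfer from the dianion into the pyranone is the second threat. It is held down by the low temperature and by leaving no free naphthalenide.
- Fallback, from 12 back to 13: the acylate oxygen is acylated instead of alkylated. Cation exchange of 12 with Me4NBr in degassed water should give the storable tetramethylammonium acylpentacarbonylchromate F7. Acetyl bromide (1 equiv, CH2Cl2, −40 °C), which does not alkylate the ring carbonyl, converts it into the acetoxycarbene complex pentacarbonyl{acetoxy[6-(2,4-dibenzyloxyphenyl)-4-oxo-4H-pyran-2-yl]methylidene}chromium F8. Methanol then displaces acetate by addition–elimination at the carbene carbon (−40 to −20 °C) and gives 13.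

3. Step 10.
- Risk: the emerging trihydroxyarene, a hydroquinone monoether with two more donors, may be oxidized further by peroxide or air (quinone formation, breakdown of ring A).
- Risk: one hindered C–B bond may be protonated off before oxygen migration.
- Fallback, from 20 back to 23: the 5-OH is capped first, which lowers the oxidation sensitivity and removes the need for selective methylation. BnBr and K2CO3 in DMF at 60 °C should give 5-benzyloxy-2-(2,4-dibenzyloxyphenyl)-8-methoxy-6,7-bis(pinacolboryl)chromen-4-one F9. Buffered H2O2 gives 5-benzyloxy-2-(2,4-dibenzyloxyphenyl)-6,7-dihydroxy-8-methoxychromen-4-one F10. Excess MeI and K2CO3 give 5-benzyloxy-2-(2,4-dibenzyloxyphenyl)-6,7,8-trimethoxychromen-4-one F11. Hydrogenolysis under the conditions of step 12 removes all three benzyl groups and gives 23.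

**Further compounds**
F1 | step 9 | 1-[2-(2,4-dibenzyloxyphenyl)-2-oxoethyl]pyridinium iodide | O=C(C[n+]1ccccc1)c1ccc(OCc2ccccc2)cc1OCc1ccccc1.[I-]
F2 | step 9 | 2,4-dibenzyloxybenzoic acid | O=C(O)c1ccc(OCc2ccccc2)cc1OCc1ccccc1
F3 | step 9 | 2,4-dibenzyloxybenzoyl chloride | O=C(Cl)c1ccc(OCc2ccccc2)cc1OCc1ccccc1
F4 | step 9 | 2'-hydroxy-3',4',5',6'-tetramethoxyacetophenone (purchased partner) | CC(=O)c1c(O)c(OC)c(OC)c(OC)c1OC
F5 | step 9 | 1-(2,4-dibenzyloxyphenyl)-3-(2-hydroxy-3,4,5,6-tetramethoxyphenyl)propane-1,3-dione | COc1c(O)c(C(=O)CC(=O)c2ccc(OCc3ccccc3)cc2OCc2ccccc2)c(OC)c(OC)c1OC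
F6 | step 9 | 2-(2,4-dibenzyloxyphenyl)-5,6,7,8-tetramethoxychromen-4-one | COc1c(OC)c(OC)c2c(=O)cc(-c3ccc(OCc4ccccc4)cc3OCc3ccccc3)oc2c1OC
F7 | step 7 | tetramethylammonium pentacarbonyl[6-(2,4-dibenzyloxyphenyl)-4-oxo-4H-pyran-2-carbonyl]chromate | C[N+](C)(C)C.[O-]C(c1cc(=O)cc(-c2ccc(OCc3ccccc3)cc2OCc2ccccc2)o1)=[Cr](=C=O)(=C=O)(=C=O)(=C=O)=C=O
F8 | step 7 | pentacarbonyl{acetoxy[6-(2,4-dibenzyloxyphenyl)-4-oxo-4H-pyran-2-yl]methylidene}chromium | CC(=O)OC(c1cc(=O)cc(-c2ccc(OCc3ccccc3)cc2OCc2ccccc2)o1)=[Cr](=C=O)(=C=O)(=C=O)(=C=O)=C=O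
F9 | step 10 | 5-benzyloxy-2-(2,4-dibenzyloxyphenyl)-8-methoxy-6,7-bis(pinacolboryl)chromen-4-one | COc1c(B2OC(C)(C)C(C)(C)O2)c(B2OC(C)(C)C(C)(C)O2)c(OCc2ccccc2)c2c(=O)cc(-c3ccc(OCc4ccccc4)cc3OCc3ccccc3)oc12
F10 | step 10 | 5-benzyloxy-2-(2,4-dibenzyloxyphenyl)-6,7-dihydroxy-8-methoxychromen-4-one | COc1c(O)c(O)c(OCc2ccccc2)c2c(=O)cc(-c3ccc(OCc4ccccc4)cc3OCc3ccccc3)oc12
F11 | step 10 | 5-benzyloxy-2-(2,4-dibenzyloxyphenyl)-6,7,8-trimethoxychromen-4-one | COc1c(OC)c(OCc2ccccc2)c2c(=O)cc(-c3ccc(OCc4ccccc4)cc3OCc3ccccc3)oc2c1OC
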